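Take a ratio: in Thursday's run, target at 80.0 min over target at 40.0 min reads 4.35 for twice the time. Growth with the square of time looks like this, and the slow start is an induction period.

| flask | solid substrate | partner | temperature | remark | time |
|---|---|---|---|---|---|
| Sunday's | 0.70 M | 1.1 equiv | 5 °C | run made earlier |  |
| Thursday's | 1 M | 1.1 equiv | 25 °C | run made earlier |  |
| Saturday's | 1.4 M | 0.55 equiv | 5 °C | run made earlier |  |
| dawn | 1.4 M | 1.10 equiv | 40 °C |  | 1.0 h |
| spring | 1.4 M | 1.10 equiv | 25 °C |  | 1.0 h |
| midnight | 1.4 M | 1.10 equiv | 10 °C |  | 1.0 h |

| Sunday's: time / h | Sunday's: target / % | Thursday's: time / min | Thursday's: target / % | Saturday's: time / h | Saturday's: target / % |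
|---|---|---|---|---|---|
| 0.250 | 0 | 6.00 | 0.5 | 0.250 | 1.3 |
| 1.00 | 0 | 10.0 | 1.1 | 0.500 | 0.2 |
| 1.33 | 1.0 | 20.0 | 0.6 | 1.00 | 0 |
| 2.50 | 2.2 | 40.0 | 3.7 | 2.00 | 0 |
| 4.00 | 1.8 | 80.0 | 16.1 | 4.00 | 1.1 |

(standard deviation of a reading: 1 percentage point)

- solid, in amounts per volume of the solution: solid substrate
- at the start none of the solid substrate is in solution
- what has only dissolved of solid substrate counts as not reacted

* the flask with the highest amount of target, in percent of the solid substrate charged ("all alike" if they lie within 1.5 percentage points) (dawn / spring / midnight / all alike)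
* final target, as a percentage of the solid substrate charged, in dawn
* final target, as a percentage of the solid substrate charged, in spring
* final target, as a percentage of the solid substrate charged, in midnight

I argue from that ramp. Add a run's last three readings, divide by the sum of their squared times, and multiply by the square of 1.0 h. Thursday's run gives 8.74%, and Sunday's gives 0.208%. Call this the hour mark, the target a flask holds at 1.0 h while it stays on its time-squared ramp.

From Sunday's run at 5 °C to Thursday's run at 25 °C, which also differ in the charge of solid substrate, the mark reads higher by a factor of 42.0, with the scatter of both runs in it. I book that factor on temperature and assume the same factor for each equal step in temperature. Midnight then gets 0.530%. Dawn gets 144%, more than the whole charge, so I cut dawn at the charge.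

Sunday's and Saturday's runs share [partner] of 0.770 M, yet Saturday's mark is lower, at 0.0524%. That is a weak reading at this scatter, but I take it that the mark follows equivalents, and I give spring Thursday's 8.74% unchanged.

The forecast reads the same induction but lets percent target rise with [partner], and it stops dawn short of the charge because “depletion and dissolution limit the yield”. It says 70% for dawn, 12% for spring and 0.8% for midnight, with dawn richest.

The flasks give 25.5% at dawn, 8.80% in spring and 0.551% at midnight, so dawn leads. Dawn lies 45 percentage points below the forecast and further still below my cut, and at 1.00 h it holds 74.5% as intermediate.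

    starting material → intermediate (k = 4.75 × 10⁻⁴ s⁻¹, Ea = 90.0 kJ mol⁻¹)
    partner + intermediate ⇌ target (K = 1.70 L mol⁻¹, k = 1.01 × 10⁻⁴ L mol⁻¹ s⁻¹, Ea = 61.0 kJ mol⁻¹, ΔH = −34.0 kJ mol⁻¹)
    2 partner → homo product (k = 3.05 × 10⁻⁵ L mol⁻¹ s⁻¹, Ea = 76.0 kJ mol⁻¹)
    solid substrate ⇌ starting material, rate k4*(cs4 - [starting material]) while solid is left; crystals form when [starting material] > cs4 (solubility = 0.550 M, k = 0.00300 s⁻¹)
    (constants at 25 °C)

My ramp loses at dawn, but spring and midnight are its ground, with 8.74% against 8.80% and 0.530% against 0.551%. Take the spring flask at 0 °C: the same factor puts its hour mark at 0.0818%, and that flask gives 0.0571%.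

The data are calculated with made-up constants, and the scatter is random.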